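All runs stem from a simulated flask with constants of no real substance; the scatter is artificial.

Which of target and isomer of the product leads in this flask, and what is the target's share at each asked time?

| flask | substrate | coupling partner | remark | time |
|---|---|---|---|---|
| Saturday's | 1.4 M | 1 M | run made earlier |  |
| Sunday's | 2.2 M | 1 M | run made earlier |  |
| flask | 1.0 M | 1.00 M |  | 5.0 h |

- Saturday's (time / h: target / %, isomer of the product / %): 0.417: 18, 6; 0.833: 34, 17; 1.33: 48, 20; 2.50: 59, 27; 5.00: 68, 33
- Sunday's (time / h: target / %, isomer of the product / %): 0.417: 18, 7; 1.33: 48, 23; 2.50: 61, 27; 4.00: 65, 29; 5.00: 70, 30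

(scatter of a reading: 1.5 percentage points)

1. share of target in target plus isomer of the product at 3.0 min
2. share of target in target plus isomer of the product at 30 min
3. share of target in target plus isomer of the product at 5.0 h
4. which of target and isomer of the product there is more of at 5.0 h



1. You take over a closed, stirred flask of substrate and coupling partner. I reckon the end first.

2. At 5.00 h, Saturday's run gives a target share of 67.3% and Sunday's gives 70.0%. Their substrate charges were 1.4 M and 2.2 M.

3. Pooling both gives 68.7%. I call this the end share, the late value of target over target plus isomer of the product.

4. Saturday's share at 2.50 h is already 68.6%. Don't wait past 5.0 h for a better one. I expect this flask to show the end share at 5.0 h, with target leading.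

5. The first readings, at 0.417 h, give 75.0% and 72.0%, both higher than the end share. These are small readings with a large scatter. Still, I put this flask above the end share at 3.0 min, by an amount the readings don't give.

6. The forecast gives 70% at 3.0 min (range 60% to 79%), 69% at 30 min and 69% at 5.0 h, with target leading. Its ground is “The share does not drift with time”. There it differs from me.

The flask gives 89.1%, 70.9% and 68.5%, with target leading.

    target ⇌ isomer of the product (K = 0.460, k = 0.130 min⁻¹)
    intermediate A ⇌ intermediate B (K = 0.380, k = 1.50 min⁻¹)
    substrate → intermediate C (k = 0.460 min⁻¹)
    intermediate C → target (k = 0.0160 min⁻¹)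
    substrate + coupling partner ⇌ intermediate A (K = 3.00 L mol⁻¹, k = 0.190 L mol⁻¹ min⁻¹)

The flask's share falls from 89.1% to 68.5%, against my end share of 68.7%. At 5.0 h the flask's share stands at the equilibrium value of target and isomer of the product, 68.5%, which is thermodynamic control. The relaxation half-life of 1.68 min is far shorter than 5.0 h. The neighbouring flask is charged with 0.40 M of substrate, which makes 2.50 equiv of coupling partner. I again reckon 68.7% for it at 5.0 h. It gives 68.5%, with target at 67.8% and isomer of the product at 31.1% of the substrate charged.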